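## The problem

- The flavone skeleton is routine; the difficulty is ring A. All six of its carbons are substituted: C4a carries the C4 carbonyl, and C5, C6, C7, C8 and C8a carry five adjacent oxygens.
- These oxygens alternate in state: O5 and O7 must end as free hydroxyl, O6 and O8 as methyl ethers, and O1 (on C8a) inside ring C. Ring C adds a third methyl ether (O3) and ring B a third free phenol (O4').
- The target has no stereocenter. The whole problem is which oxygen sits where and in which state.
- The finished ring A is fragile. O5 and O8 are para, so oxidants lead to the 5,8-quinone; Lewis acids strip the methyl groups at O3 and O6; hot base opens the γ-pyrone. Differentiating the oxygens late, on the aromatic ring, is therefore unattractive.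
- The feature that opens a different plan: C5–C6–C7–C8 are four adjacent oxygen-bearing carbons with O5 and O8 para, which is the substitution pattern of a 2,3-dioxygenated hydroquinone and so the four-carbon ring of a squaric ester.
- The carbon that joins this unit to the rest, C8a, is the carbon next to the ring oxygen of a γ-pyrone (rings B and C taken as a preformed 2-aryl-3-methoxypyranone). That C–H can be metalated, and its neighbour C4a carries the hydrogen that is lost on aromatization.
- In the cyclobutenone that results, each of the four oxygens is distinct by position. The one that becomes O7 is the only vinylogous-ester oxygen, and its 1,3-dionate is mirror-symmetric, so it can be exchanged without any regiochemical question.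

## Retrosynthesis

**15 from 14.** The two O–CH2OCH3 bonds at O7 and O4' are cut. Methoxymethyl (MOM) ethers are chosen over benzyl or silyl because they survive a lithium amide, hydroxide and 110 °C. They come off with protic acid, which leaves the three methyl ethers untouched. The forward step must only avoid Lewis acids.

**14 from 11 (key disconnection, through 13 and 12).** The C4a–C5 bond of ring A is cut and C5 is joined to C8 instead, which turns the benzene ring into the cyclobutenone 11 attached to C6 of a γ-pyrone.
- The neighbouring cuts in ring C (O1–C2 with C2–C3, or C4–C4a, or C8a–O1) all leave the hexasubstituted benzene intact and push the whole difficulty into a pentaoxygenated arene. This cut removes ring A altogether.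
- The precursor 11 is much simpler: it has no benzene ring, and its four oxygens are already told apart (C1 carbonyl, C2 enol ether, C3 vinylogous acetal ester, C4 tertiary ether).
- The forward reaction must open the four-membered ring with the pyranone turned inward, close onto C5 of the pyranone (via ketene 12 and dienone 13), and tautomerize.

**11 from 9 (through 10).** The O–CH3 bond at the C3 oxygen is exchanged for O–MOM. This is done here and not on the flavone because in 9 this is the only alkoxy group of a vinylogous ester, whereas after aromatization it would be one of four aryl methyl ethers. The dionate 10 has a mirror plane through C2 and C4, so re-alkylation on either oxygen gives 11. The forward step needs a nucleophile that attacks C3 and spares the ring carbonyl and the pyranone.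

**9 from 8, and 8 from 5 and 6 (through 7).** The O–CH3 bond of the tertiary ether and the C8–C8a bond (cyclobutenone C4 to pyranone C6) are cut.
- Attachment through C6 of the pyranone, not C5, is essential: only then does the exchangeable vinylogous-ester oxygen map onto C7 and the ketene oxygen onto the free 5-OH.
- C6 is also the position next to the ring oxygen, which a hindered lithium amide deprotonates.
- Dimethyl squarate 6 is symmetric, so the addition of 7 has no regiochemistry. The precursors are one catalogue compound and a monocyclic pyranone.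

**5 from 3 and 4.** The C2–C1' bond between pyranone and ring B is cut (Suzuki–Miyaura coupling). This is preferred to building the pyranone from an acyclic tricarbonyl compound because a 3-oxygenated pyranone is commercial and the boronic acid 4 brings ring B with its protected phenol.

**3 from 2, and 2 from 1.** The O–CH3 and C2–Br bonds are cut. The enol of 1 directs the electrophile to C2, the only carbon that must be functionalized.

## Roads not taken

**Alternative 1:** the obvious route.
- Cut: O1–C2 and C2–C3 of ring C.
- Forward key step: Allan–Robinson (or Baker–Venkataraman) annulation of the pentaoxygenated ketone A1 with 4-(benzyloxy)benzoic anhydride.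
- A1 comes from the resorcinol A2 by acylation at its single free position. That acylation has no regiochemical problem, because A2 is mirror-symmetric.
- Why the chosen plan is better: the key step forms only the easy bonds. The hard part, five adjacent and differentiated oxygens on one benzene ring, must be built by a linear series of substitutions and oxidations on a syringol-type arene, with every oxygen entering separately. In the chosen plan four of the ring A carbons arrive at the right oxidation level in one commercial unit, and their oxygens are differentiated by position.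

**Alternative 2:** an aryne.
- Cut: C4–C4a and C8a–O1 in one operation.
- Forward key step: fluoride removes the silyl group and one of the two equivalent triflates of the symmetric precursor A3, giving aryne A4. A carboxylate (methoxyacetic acid) adds through oxygen at the aryne carbon next to the methoxy group. The aryl anion, stabilized by the neighbouring triflate, then takes the acyl group, giving the hydroxy ketone A5.
- Why the chosen plan is better: A3 needs the same pentaoxygenated benzene as A2 plus silylation and double triflation. The aryne only replaces a Friedel–Crafts acylation that has one possible site anyway. Ring C and the hydrolysis of the remaining triflate are still to come, so the aryne adds steps and a regiochemical risk.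

**Alternative 3:** ring C closed at a carbon–carbon bond.
- Cut: C4–C4a.
- Forward key step: intramolecular acylation (P2O5/MeSO3H) of the aryl enol ether acid A6, made by O-vinylation of A2.
- Why the chosen plan is better: A2 is again required. The O-vinylation must pick one of three phenolic oxygens and set the geometry of a tetrasubstituted alkene. The closure needs strong acid in the presence of benzyl ethers and an electron-rich ring. Like the other two, it leaves the hexasubstituted benzene as a starting point instead of making it.

Key step: step 7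

Remark on the chemistry: Pyr stands for the group 5-methoxy-6-[4-(methoxymethoxy)phenyl]-4-oxo-4H-pyran-2-yl. Compounds 8, 9, 11 and 13 have one stereocenter, are handled as racemates, and lose it on aromatization. Compounds 1, 4 and 6 are taken as catalogue chemicals, and LiTMP (lithium 2,2,6,6-tetramethylpiperidide) is added as a preformed solution.

## Steps

Step 1
Reactants: 1 3-hydroxy-4H-pyran-4-one
Product: 2 2-bromo-3-hydroxy-4H-pyran-4-one
Conditions: NBS (1.05 equiv), MeCN, 0 °C to rt
Reagents that add atoms: N-bromosuccinimide, O=C1CCC(=O)N1Br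
Why: Electrophilic bromination of an enol; C2 is the β-carbon of the C3 enol and the site at which 3-hydroxy-4-pyranones take up electrophiles, while C5 and C6 lack this activation.

Step 2
Reactants: 2 2-bromo-3-hydroxy-4H-pyran-4-one
Product: 3 2-bromo-3-methoxy-4H-pyran-4-one
Conditions: MeI, K2CO3, acetone, 40 °C
Reagents that add atoms: iodomethane, CI
Why: Williamson O-methylation of the acidic enolic hydroxyl; the mild carbonate base leaves the bromopyranone intact.

Step 3
Reactants: 3 2-bromo-3-methoxy-4H-pyran-4-one; 4 [4-(methoxymethoxy)phenyl]boronic acid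
Product: 5 3-methoxy-2-[4-(methoxymethoxy)phenyl]-4H-pyran-4-one
Conditions: PdCl2(dppf) (5 mol %), K3PO4, 1,4-dioxane/H2O 10:1, 80 °C
Reagents that add atoms: none
Why: Suzuki–Miyaura coupling; the C2–Br bond is that of a β-bromo enone and adds readily to zerovalent palladium, and the MOM ether and the pyranone tolerate phosphate base.

Step 4
Reactants: 5 3-methoxy-2-[4-(methoxymethoxy)phenyl]-4H-pyran-4-one; 6 3,4-dimethoxycyclobut-3-ene-1,2-dione (dimethyl squarate)
Product: 8 4-hydroxy-2,3-dimethoxy-4-Pyr-cyclobut-2-en-1-one (racemic), via 6-lithiopyranone 7 (not isolated)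
Conditions: LiTMP (1.1 equiv), THF, –78 °C, 15 min; cannulation into 6 (1.5 equiv), THF, –78 °C; AcOH, –78 °C
Reagents that add atoms: none
Why: Deprotonation of the γ-pyrone C–H next to the ring oxygen by a hindered lithium amide (as at C2 of chromones), followed by 1,2-addition of the vinyllithium to one of the two equivalent carbonyl groups of the squaric ester; inverse addition to excess 6 and a cold acidic quench prevent double addition and opening of the alkoxide, and the new stereocenter is formed as a racemate.

Step 5
Reactants: 8 4-hydroxy-2,3-dimethoxy-4-Pyr-cyclobut-2-en-1-one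
Product: 9 2,3,4-trimethoxy-4-Pyr-cyclobut-2-en-1-one (racemic)
Conditions: MeI (10 equiv), Ag2O (3 equiv), MeCN, rt, dark
Reagents that add atoms: iodomethane, CI
Why: Purdie methylation, the usual way to turn 4-hydroxycyclobutenones into their 4-methoxy ethers without forming a free alkoxide that would fragment the ring; this methyl group later directs the ring opening and ends as the 8-OMe.

Step 6
Reactants: 9 2,3,4-trimethoxy-4-Pyr-cyclobut-2-en-1-one
Product: 11 2,4-dimethoxy-3-(methoxymethoxy)-4-Pyr-cyclobut-2-en-1-one (racemic), via lithium dionate 10 (not isolated)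
Conditions: LiOH (1.05 equiv), THF/H2O 4:1, 0 °C; evaporation and drying (PhMe azeotrope); MOMCl (1.3 equiv), DMF, 0 °C
Reagents that add atoms: lithium hydroxide, [Li+].[OH-]; chloromethyl methyl ether, COCCl
Why: Saponification of a vinylogous ester by addition–elimination at C3 (as in the half-hydrolysis of squaric esters); the C2 enol ether, the C4 tertiary ether and the aryl MOM ether are inert to hydroxide, and the dionate 10 has a mirror plane through C2 and C4, so O-alkylation by the hard electrophile MOMCl gives the same constitution at either oxygen.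

Step 7
Reactants: 11 2,4-dimethoxy-3-(methoxymethoxy)-4-Pyr-cyclobut-2-en-1-one
Product: 14 5-hydroxy-3,6,8-trimethoxy-7-(methoxymethoxy)-2-[4-(methoxymethoxy)phenyl]-4H-chromen-4-one, via dienylketene 12 (not isolated), via cyclohexadienone 13 (not isolated)
Conditions: PhMe (0.01 M, degassed), 110 °C
Reagents that add atoms: none
Why: Heating opens the cyclobutenone 11 by conrotatory 4π-electrocyclic cleavage of the C1–C4 bond, and the donor methoxy group on C4 rotates outward so that the pyranonyl group turns inward and the dienylketene 12 forms with the pyranone cis to the ketene. A thermal disrotatory 6π-electrocyclization then joins the ketene carbon to C5 of the pyranone and closes ring A as a six-membered carbocycle in the 4aH-dienone 13, and enolization of the C4a–H, which lies between two carbonyl groups, gives the phenol 14 irreversibly. The closest known reaction type is the Moore rearrangement of 4-aryl-, 4-heteroaryl- and 4-alkenyl-4-alkoxycyclobutenones to hydroquinone monoethers. No stereocenter is formed: the stereocenter of 11 and that at C4a of 13 are both erased on aromatization. The selectivities needed are the torquoselectivity of the ring opening, secured by the C4 methoxy group, and the site of ring closure, for which only C5 of the pyranone is available because the other neighbour of the attachment carbon is the ring oxygen. The position of every oxygen of ring A is fixed by its place in 11 (C1=O becomes 5-OH, C2-OMe goes to C6, C3-OMOM to C7, C4-OMe to C8), so no regiochemical choice arises. High dilution in degassed toluene keeps the ketene from intermolecular reactions and the electron-rich phenol from oxidation.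

Step 8
Reactants: 14 5-hydroxy-3,6,8-trimethoxy-7-(methoxymethoxy)-2-[4-(methoxymethoxy)phenyl]-4H-chromen-4-one
Product: 15 5,7-dihydroxy-2-(4-hydroxyphenyl)-3,6,8-trimethoxy-4H-chromen-4-one
Conditions: HCl (3 M aq), MeOH, 50 °C
Reagents that add atoms: none
Why: Acid-catalysed acetal exchange removes both aryl MOM ethers; the three methyl ethers need Lewis acids or HBr for cleavage and stay in place.

## Compound list

1 | 3-hydroxy-4H-pyran-4-one | O=c1ccocc1O | starting material
2 | 2-bromo-3-hydroxy-4H-pyran-4-one | O=c1ccoc(Br)c1O | intermediate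
3 | 2-bromo-3-methoxy-4H-pyran-4-one | COc1c(Br)occc1=O | intermediate
4 | [4-(methoxymethoxy)phenyl]boronic acid | COCOc1ccc(cc1)B(O)O | starting material
5 | 3-methoxy-2-[4-(methoxymethoxy)phenyl]-4H-pyran-4-one | COCOc1ccc(cc1)-c1occc(=O)c1OC | intermediate
6 | 3,4-dimethoxycyclobut-3-ene-1,2-dione (dimethyl squarate) | COC1=C(OC)C(=O)C1=O | starting material
7 | {5-methoxy-6-[4-(methoxymethoxy)phenyl]-4-oxo-4H-pyran-2-yl}lithium | COCOc1ccc(cc1)-c1oc([Li])cc(=O)c1OC | intermediate (not isolated)
8 | 4-hydroxy-2,3-dimethoxy-4-{5-methoxy-6-[4-(methoxymethoxy)phenyl]-4-oxo-4H-pyran-2-yl}cyclobut-2-en-1-one (racemic) | COCOc1ccc(cc1)-c1oc(cc(=O)c1OC)C1(O)C(OC)=C(OC)C1=O | intermediate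
9 | 2,3,4-trimethoxy-4-{5-methoxy-6-[4-(methoxymethoxy)phenyl]-4-oxo-4H-pyran-2-yl}cyclobut-2-en-1-one (racemic) | COCOc1ccc(cc1)-c1oc(cc(=O)c1OC)C1(OC)C(OC)=C(OC)C1=O | intermediate
10 | lithium 2,4-dimethoxy-4-{5-methoxy-6-[4-(methoxymethoxy)phenyl]-4-oxo-4H-pyran-2-yl}-3-oxocyclobut-1-en-1-olate | COCOc1ccc(cc1)-c1oc(cc(=O)c1OC)C1(OC)C([O-])=C(OC)C1=O.[Li+] | intermediate (not isolated)
11 | 2,4-dimethoxy-3-(methoxymethoxy)-4-{5-methoxy-6-[4-(methoxymethoxy)phenyl]-4-oxo-4H-pyran-2-yl}cyclobut-2-en-1-one (racemic) | COCOc1ccc(cc1)-c1oc(cc(=O)c1OC)C1(OC)C(OCOC)=C(OC)C1=O | intermediate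
12 | (3Z)-2,4-dimethoxy-3-(methoxymethoxy)-4-{5-methoxy-6-[4-(methoxymethoxy)phenyl]-4-oxo-4H-pyran-2-yl}buta-1,3-dien-1-one | O=C=C(OC)/C(OCOC)=C(/OC)c1cc(=O)c(OC)c(-c2ccc(OCOC)cc2)o1 | intermediate (not isolated)
13 | 3,6,8-trimethoxy-7-(methoxymethoxy)-2-[4-(methoxymethoxy)phenyl]-4aH-chromene-4,5-dione (racemic) | O=C1C(OC)=C(OCOC)C(OC)=C2OC(c3ccc(OCOC)cc3)=C(OC)C(=O)C12 | intermediate (not isolated)
14 | 5-hydroxy-3,6,8-trimethoxy-7-(methoxymethoxy)-2-[4-(methoxymethoxy)phenyl]-4H-chromen-4-one | COc1c(OCOC)c(OC)c2oc(-c3ccc(OCOC)cc3)c(OC)c(=O)c2c1O | intermediate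
15 | 5,7-dihydroxy-2-(4-hydroxyphenyl)-3,6,8-trimethoxy-4H-chromen-4-one | COc1c(O)c(OC)c2oc(-c3ccc(O)cc3)c(OC)c(=O)c2c1O | target

## Step count and risks

Total: 8 steps. Longest linear sequence: 8 steps (1 to 15); 4 and 6 are bought and enter at steps 3 and 4.

**Step 7 (key step).**
- Most likely failure: slow 6π-closure onto the cross-conjugated C5=C6 bond of the pyranone, so that the ketene 12 is used up by dimerization or by traces of nucleophiles. Loss of the acetal-type MOM group from the vinylogous ester on heating is the second concern.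
- Fallback (ring A first; sets out from 6, returns at 15):
  - Ethyl vinyl ether is lithiated (t-BuLi, THF) to 1-ethoxyvinyllithium F1. An enol ether is the best-behaved 2π partner for this rearrangement.
  - Addition of F1 to 6 and trapping of the alkoxide with MeOTf would give 4-(1-ethoxyethenyl)-2,3,4-trimethoxycyclobut-2-en-1-one F2.
  - The exchange of step 6 (LiOH; MOMCl) would give 4-(1-ethoxyethenyl)-2,4-dimethoxy-3-(methoxymethoxy)cyclobut-2-en-1-one F3.
  - Thermolysis in toluene would give 5-ethoxy-2,4-dimethoxy-3-(methoxymethoxy)phenol F4, which has one free ring position.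
  - Hoesch acylation with methoxyacetonitrile (ZnCl2, HCl, Et2O; aqueous hydrolysis) acylates that position and removes the MOM group, giving 1-(6-ethoxy-2,4-dihydroxy-3,5-dimethoxyphenyl)-2-methoxyethan-1-one F5.
  - Allan–Robinson annulation (4-(benzyloxy)benzoic anhydride and its potassium salt, 180 °C; KOH work-up) would give 2-[4-(benzyloxy)phenyl]-5-ethoxy-7-hydroxy-3,6,8-trimethoxy-4H-chromen-4-one F6.
  - BCl3 (CH2Cl2, –78 to 0 °C) cleaves the carbonyl-chelated 5-ethyl ether and the benzyl ether to give 15.

**Step 4.**
- Most likely failure: self-condensation, because the lithiated pyranone 7 meets still-unmetalated, electrophilic 5 during the deprotonation. Partial metalation at C5 next to the carbonyl is also possible.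
- Fallback (metalation separated from carbanion reactivity; sets out from 5, returns at 8):
  - TMPZnCl·LiCl (THF, rt) would zincate 5 next to the ring oxygen to chloro{5-methoxy-6-[4-(methoxymethoxy)phenyl]-4-oxo-4H-pyran-2-yl}zinc F7, which does not attack pyranones.
  - Iodolysis (I2) would give 6-iodo-3-methoxy-2-[4-(methoxymethoxy)phenyl]-4H-pyran-4-one F8.
  - Iodine–magnesium exchange (iPrMgCl·LiCl, THF, –78 °C) is fast and complete and gives chloro{5-methoxy-6-[4-(methoxymethoxy)phenyl]-4-oxo-4H-pyran-2-yl}magnesium F9. F9 is added to 6 and quenched with AcOH to give 8.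

**Step 6.**
- Most likely failure: attack of hydroxide at the ring carbonyl with cleavage of the strained four-membered ring, or opening of the pyranone, in competition with substitution at C3.
- Fallback (the C7 oxygen is differentiated before the C–C bond is made and unmasked without a nucleophile; sets out from 6 and 7, returns at 11):
  - Exchange of one methoxy group of 6 with benzyl alcohol would give 3-(benzyloxy)-4-methoxycyclobut-3-ene-1,2-dione F10.
  - Addition of 7 gives two regioisomers, separated by chromatography: the wanted 3-(benzyloxy)-4-hydroxy-2-methoxy-4-Pyr-cyclobut-2-en-1-one F11 and 2-(benzyloxy)-4-hydroxy-3-methoxy-4-Pyr-cyclobut-2-en-1-one F12.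
  - Methylation of F11 as in step 5 would give 3-(benzyloxy)-2,4-dimethoxy-4-Pyr-cyclobut-2-en-1-one F13.
  - Hydrogenolysis (H2, Pd/C, EtOAc) of the vinylogous benzyl ester would give 3-hydroxy-2,4-dimethoxy-4-Pyr-cyclobut-2-en-1-one F14.
  - MOMCl and iPr2NEt (CH2Cl2, 0 °C) convert F14 into 11.
  - The price is a regioisomer separation that the main route avoids.

**Step 5.**
- Most likely failure: sluggish alkylation of a hindered tertiary alcohol flanked by electron-poor groups, with base-induced fragmentation of the hydroxycyclobutenone competing.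
- Fallback (the C8 methyl group is introduced after the ring expansion; sets out from 8, returns at 14):
  - Silylation (TBSOTf, 2,6-lutidine, CH2Cl2, –78 °C) would give 4-[(tert-butyldimethylsilyl)oxy]-2,3-dimethoxy-4-Pyr-cyclobut-2-en-1-one F15.
  - The exchange of step 6 would give 4-[(tert-butyldimethylsilyl)oxy]-2-methoxy-3-(methoxymethoxy)-4-Pyr-cyclobut-2-en-1-one F16.
  - Thermolysis as in step 7 would give 8-[(tert-butyldimethylsilyl)oxy]-5-hydroxy-3,6-dimethoxy-7-(methoxymethoxy)-2-[4-(methoxymethoxy)phenyl]-4H-chromen-4-one F17.
  - CsF and MeI in degassed DMF remove the silyl group and methylate the liberated 8-phenoxide in one flask. The 5-hydroxyl, hydrogen-bonded to the C4 carbonyl, stays free, and the product is 14.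

## Further compounds

F1 | step 7 | 1-ethoxyvinyllithium | [Li]C(=C)OCC
F2 | step 7 | 4-(1-ethoxyethenyl)-2,3,4-trimethoxycyclobut-2-en-1-one (racemic) | C=C(OCC)C1(OC)C(OC)=C(OC)C1=O
F3 | step 7 | 4-(1-ethoxyethenyl)-2,4-dimethoxy-3-(methoxymethoxy)cyclobut-2-en-1-one (racemic) | C=C(OCC)C1(OC)C(OCOC)=C(OC)C1=O
F4 | step 7 | 5-ethoxy-2,4-dimethoxy-3-(methoxymethoxy)phenol | CCOc1cc(O)c(OC)c(OCOC)c1OC
F5 | step 7 | 1-(6-ethoxy-2,4-dihydroxy-3,5-dimethoxyphenyl)-2-methoxyethan-1-one | COCC(=O)c1c(O)c(OC)c(O)c(OC)c1OCC
F6 | step 7 | 2-[4-(benzyloxy)phenyl]-5-ethoxy-7-hydroxy-3,6,8-trimethoxy-4H-chromen-4-one | CCOc1c(OC)c(O)c(OC)c2oc(-c3ccc(OCc4ccccc4)cc3)c(OC)c(=O)c12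
F7 | step 4 | chloro{5-methoxy-6-[4-(methoxymethoxy)phenyl]-4-oxo-4H-pyran-2-yl}zinc | COCOc1ccc(cc1)-c1oc([Zn]Cl)cc(=O)c1OC
F8 | step 4 | 6-iodo-3-methoxy-2-[4-(methoxymethoxy)phenyl]-4H-pyran-4-one | COCOc1ccc(cc1)-c1oc(I)cc(=O)c1OC
F9 | step 4 | chloro{5-methoxy-6-[4-(methoxymethoxy)phenyl]-4-oxo-4H-pyran-2-yl}magnesium | COCOc1ccc(cc1)-c1oc([Mg]Cl)cc(=O)c1OC
F10 | step 6 | 3-(benzyloxy)-4-methoxycyclobut-3-ene-1,2-dione | COC1=C(OCc2ccccc2)C(=O)C1=O
F11 | step 6 | 3-(benzyloxy)-4-hydroxy-2-methoxy-4-{5-methoxy-6-[4-(methoxymethoxy)phenyl]-4-oxo-4H-pyran-2-yl}cyclobut-2-en-1-one (racemic) | COCOc1ccc(cc1)-c1oc(cc(=O)c1OC)C1(O)C(OCc2ccccc2)=C(OC)C1=O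
F12 | step 6 | 2-(benzyloxy)-4-hydroxy-3-methoxy-4-{5-methoxy-6-[4-(methoxymethoxy)phenyl]-4-oxo-4H-pyran-2-yl}cyclobut-2-en-1-one (racemic) | COCOc1ccc(cc1)-c1oc(cc(=O)c1OC)C1(O)C(OC)=C(OCc2ccccc2)C1=O
F13 | step 6 | 3-(benzyloxy)-2,4-dimethoxy-4-{5-methoxy-6-[4-(methoxymethoxy)phenyl]-4-oxo-4H-pyran-2-yl}cyclobut-2-en-1-one (racemic) | COCOc1ccc(cc1)-c1oc(cc(=O)c1OC)C1(OC)C(OCc2ccccc2)=C(OC)C1=O
F14 | step 6 | 3-hydroxy-2,4-dimethoxy-4-{5-methoxy-6-[4-(methoxymethoxy)phenyl]-4-oxo-4H-pyran-2-yl}cyclobut-2-en-1-one (racemic) | COCOc1ccc(cc1)-c1oc(cc(=O)c1OC)C1(OC)C(O)=C(OC)C1=O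
F15 | step 5 | 4-[(tert-butyldimethylsilyl)oxy]-2,3-dimethoxy-4-{5-methoxy-6-[4-(methoxymethoxy)phenyl]-4-oxo-4H-pyran-2-yl}cyclobut-2-en-1-one (racemic) | COCOc1ccc(cc1)-c1oc(cc(=O)c1OC)C1(O[Si](C)(C)C(C)(C)C)C(OC)=C(OC)C1=O
F16 | step 5 | 4-[(tert-butyldimethylsilyl)oxy]-2-methoxy-3-(methoxymethoxy)-4-{5-methoxy-6-[4-(methoxymethoxy)phenyl]-4-oxo-4H-pyran-2-yl}cyclobut-2-en-1-one (racemic) | COCOc1ccc(cc1)-c1oc(cc(=O)c1OC)C1(O[Si](C)(C)C(C)(C)C)C(OCOC)=C(OC)C1=O
F17 | step 5 | 8-[(tert-butyldimethylsilyl)oxy]-5-hydroxy-3,6-dimethoxy-7-(methoxymethoxy)-2-[4-(methoxymethoxy)phenyl]-4H-chromen-4-one | COc1c(OCOC)c(O[Si](C)(C)C(C)(C)C)c2oc(-c3ccc(OCOC)cc3)c(OC)c(=O)c2c1O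
A1 | alternative 1 | 1-[4-(benzyloxy)-2,6-dihydroxy-3,5-dimethoxyphenyl]-2-methoxyethan-1-one | COCC(=O)c1c(O)c(OC)c(OCc2ccccc2)c(OC)c1O
A2 | alternative 1 | 5-(benzyloxy)-4,6-dimethoxybenzene-1,3-diol | COc1c(O)cc(O)c(OC)c1OCc1ccccc1
A3 | alternative 2 | 5-(benzyloxy)-4,6-dimethoxy-2-(trimethylsilyl)-1,3-phenylene bis(trifluoromethanesulfonate) | COc1c(OCc2ccccc2)c(OC)c(OS(=O)(=O)C(F)(F)F)c([Si](C)(C)C)c1OS(=O)(=O)C(F)(F)F
A4 | alternative 2 | 3-(benzyloxy)-2,4-dimethoxy-5,6-didehydrophenyl trifluoromethanesulfonate (aryne) | COC1=C(OCc2ccccc2)C(OC)=C(OS(=O)(=O)C(F)(F)F)C#C1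
A5 | alternative 2 | 3-(benzyloxy)-5-hydroxy-2,4-dimethoxy-6-(methoxyacetyl)phenyl trifluoromethanesulfonate | COCC(=O)c1c(O)c(OC)c(OCc2ccccc2)c(OC)c1OS(=O)(=O)C(F)(F)F
A6 | alternative 3 | (E)-3-[4-(benzyloxy)phenyl]-3-[3-(benzyloxy)-5-hydroxy-2,4-dimethoxyphenoxy]-2-methoxyprop-2-enoic acid | OC(=O)/C(OC)=C(/c1ccc(OCc2ccccc2)cc1)Oc1cc(O)c(OC)c(OCc2ccccc2)c1OC
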